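Numbering used below: ring C1 bears CH2OH, C1=C2 is the ring olefin next to it, C4 is the stereocenter, C7=C8 (Z) and C11=C12 (E) carry the methyl groups, and C2' is the side-chain carbon bonded to C4. The enabling feature is that C4 is an sp3 methine between two ring CH2 groups (C3, C5) bonded to the sp2 carbon C2' of a methylidene unit (C2'=CH2); this is the footprint of a secondary boronic ester joined to a 1-substituted vinyllithium by Zweifel olefination.
Cuts, in order: CH2OH back to CO2Me; ring bond C1=C2 (intramolecular Still–Gennari olefination, the only ring closure) and C1–C14 (phosphonoacetate alkylation); C4–C2' (Zweifel coupling with the C8 unit from sulcatone); C3–C4 (lithiation–borylation with a two-carbon boronate); C12–C13 and C11–CH3 (carboalumination and epoxide opening of an enyne from nerylacetone).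
Forward: the chloro-polyene chain is built from nerylacetone, ring C4 is then assembled around boron from three components (chain benzoate, two-carbon boronate, C8 alkenyllithium) by two consecutive 1,2-metallate shifts, and the 14-membered ring is closed last at C1=C2.
Stereochemistry: C4 (R) comes from (−)-sparteine-directed lithiation and is relayed by inversion (step 9) and retention (step 12); 7Z comes from nerylacetone, 11E from syn carboalumination, 1Z from the Still–Gennari closure.

Key step: step 12

Remark: stereocenters that are formed and destroyed on the way (bromohydrin, epoxide, iodoboronate, phosphorus-bearing carbon) are carried as mixtures, and (−)-sparteine is used in stoichiometric amount.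

Step 1
Reactants: 1 nerylacetone, (5Z)-6,10-dimethylundeca-5,9-dien-2-one
Product: 3 (5Z)-6,10-dimethylundeca-5,9-dien-1-yne, via enol phosphate 2 (not isolated)
Conditions: LiN(iPr)2 (1.05 equiv), THF, −78 °C; ClP(O)(OEt)2, −78 °C → rt; then LiN(iPr)2 (2.3 equiv), THF, −78 °C → rt; NH4Cl aq
Reagents that add atoms: none
Why: Kinetic deprotonation at the methyl group gives the terminal enolate, and its enol phosphate undergoes base-induced elimination to the terminal alkyne (alkyne synthesis from a methyl ketone via the enol phosphate), which leaves the Z trisubstituted olefin untouched and creates no stereocenter.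

Step 2
Reactants: 3 (5Z)-6,10-dimethylundeca-5,9-dien-1-yne
Product: 6 (3E,7Z)-4,8,12-trimethyltrideca-3,7,11-trien-1-ol, via alkenylalane 4 (not isolated), via lithium aluminate 5 (not isolated)
Conditions: Me3Al (2 equiv), Cp2ZrCl2 (0.25 equiv), CH2Cl2, 0 °C → rt; volatiles removed, hexane; nBuLi (1 equiv), −78 → 0 °C; ethylene oxide (3 equiv), THF, −78 °C → rt; 3 M HCl, 0 °C
Reagents that add atoms: trimethylaluminium, C[Al](C)C; ethylene oxide, C1CO1
Why: Zirconium-catalysed syn carboalumination of the terminal alkyne (Negishi carboalumination) puts CH3 on the internal and aluminium on the terminal carbon and so fixes the E geometry of the new trisubstituted olefin, and the lithium aluminate made with nBuLi opens ethylene oxide with retention at the alkenyl carbon to add the two-carbon alcohol arm.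

Step 3
Reactants: 6 (3E,7Z)-4,8,12-trimethyltrideca-3,7,11-trien-1-ol
Product: 7 (6Z,10E)-13-chloro-2,6,10-trimethyltrideca-2,6,10-triene
Conditions: N-chlorosuccinimide (1.2 equiv), PPh3 (1.2 equiv), THF, 0 °C → rt
Reagents that add atoms: N-chlorosuccinimide, O=C1CCC(=O)N1Cl
Why: Appel-type chlorination: chloride displaces the alkoxyphosphonium ion of the primary alcohol by SN2 under neutral conditions that spare the three olefins, and the chloride then serves as an organolithium-stable placeholder for the later leaving group.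

Step 4
Reactants: 7 (6Z,10E)-13-chloro-2,6,10-trimethyltrideca-2,6,10-triene
Product: 9 3-[(3Z,7E)-10-chloro-3,7-dimethyldeca-3,7-dien-1-yl]-2,2-dimethyloxirane (racemic), via bromohydrin 8 (not isolated)
Conditions: N-bromosuccinimide (1.05 equiv), THF/H2O (2:1), 0 °C; then K2CO3, MeOH, rt
Reagents that add atoms: water, O
Why: Bromohydrin formation in aqueous THF is fastest at the terminal, least hindered isopropylidene olefin of the coiled polyene with water adding at the tertiary carbon, and carbonate closes the epoxide by intramolecular SN2 (bromohydrin–epoxide sequence), the new center being racemic and destroyed in step 5.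

Step 5
Reactants: 9 3-[(3Z,7E)-10-chloro-3,7-dimethyldeca-3,7-dien-1-yl]-2,2-dimethyloxirane
Product: 10 (4Z,8E)-11-chloro-4,8-dimethylundeca-4,8-dienal
Conditions: H5IO6 (1.2 equiv), THF/Et2O, 0 °C
Reagents that add atoms: none
Why: Periodic acid hydrolyses the trisubstituted epoxide and cleaves the C–C bond oxidatively (glycol cleavage) to the aldehyde and acetone, conditions to which isolated olefins and the alkyl chloride are inert.

Step 6
Reactants: 10 (4Z,8E)-11-chloro-4,8-dimethylundeca-4,8-dienal
Product: 11 (4Z,8E)-11-chloro-4,8-dimethylundeca-4,8-dien-1-ol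
Conditions: NaBH4, MeOH, 0 °C
Reagents that add atoms: none
Why: Borohydride reduction of the aldehyde to the primary alcohol is chemoselective over the alkyl chloride and the olefins and touches no stereocenter.

Step 7
Reactants: 11 (4Z,8E)-11-chloro-4,8-dimethylundeca-4,8-dien-1-ol
Product: 12 (4Z,8E)-11-chloro-4,8-dimethylundeca-4,8-dien-1-yl 2,4,6-tri(propan-2-yl)benzoate
Conditions: 2,4,6-tri(propan-2-yl)benzoic acid (1.2 equiv), PPh3, diisopropyl azodicarboxylate, THF, 0 °C → rt
Reagents that add atoms: 2,4,6-tri(propan-2-yl)benzoic acid, CC(C)c1cc(C(C)C)c(C(=O)O)c(C(C)C)c1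
Why: Mitsunobu esterification of the primary alcohol installs the hindered 2,4,6-triisopropylbenzoate, which resists attack by sBuLi at the carbonyl group, directs the α-lithiation of step 9 and later acts as the leaving group of the 1,2-shift.

Step 8
Reactants: 13 (2-bromoethoxy)(tert-butyl)dimethylsilane
Product: 14 tert-butyldimethyl[2-(4,4,5,5-tetramethyl-1,3,2-dioxaborolan-2-yl)ethoxy]silane
Conditions: B2pin2 (1.5 equiv), CuI (10 mol %), PPh3 (13 mol %), LiOMe (2 equiv), DMF, rt
Reagents that add atoms: bis(pinacolato)diboron, CC1(C)OB(OC1(C)C)B1OC(C)(C)C(C)(C)O1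
Why: Copper-catalysed borylation of the primary alkyl bromide with B2pin2 (alkyl halide borylation) gives the two-carbon boronic ester, a substrate class (2-alkoxyethyl bromides) for which this reaction is established.

Step 9
Reactants: 12 (4Z,8E)-11-chloro-4,8-dimethylundeca-4,8-dien-1-yl 2,4,6-tri(propan-2-yl)benzoate; 14 tert-butyldimethyl[2-(4,4,5,5-tetramethyl-1,3,2-dioxaborolan-2-yl)ethoxy]silane
Product: 17 tert-butyl{[(3R,6Z,10E)-13-chloro-6,10-dimethyl-3-(4,4,5,5-tetramethyl-1,3,2-dioxaborolan-2-yl)trideca-6,10-dien-1-yl]oxy}dimethylsilane, via lithiated benzoate 15 (not isolated), via boronate complex 16 (not isolated)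
Conditions: sBuLi (1.3 equiv), (−)-sparteine (1.3 equiv), Et2O, −78 °C, 5 h; 14 (1.5 equiv), −78 °C, 1 h; then 35 °C, 12 h
Reagents that add atoms: none
Why: Lithiation–borylation: sBuLi/(−)-sparteine removes the pro-S α-hydrogen of the benzoate to give a configurationally stable (S)-α-lithio ester, boronate 14 traps it with retention, and the two-carbon alkyl group then migrates from boron to carbon with inversion while the benzoate leaves, which sets ring C4 of the target as the (R) carbon–boron stereocenter under reagent control.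

Step 10
Reactants: 18 sulcatone, 6-methylhept-5-en-2-one
Product: 20 6-methylhept-5-en-1-yne, via enol phosphate 19 (not isolated)
Conditions: LiN(iPr)2 (1.05 equiv), THF, −78 °C; ClP(O)(OEt)2, −78 °C → rt; then LiN(iPr)2 (2.3 equiv), THF, −78 °C → rt; NH4Cl aq
Reagents that add atoms: none
Why: As in step 1, kinetic enolisation at the methyl group, enol phosphate formation and base-induced elimination convert the methyl ketone into the terminal alkyne (alkyne synthesis from a methyl ketone) without touching the trisubstituted olefin.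

Step 11
Reactants: 20 6-methylhept-5-en-1-yne
Product: 22 2-bromo-6-methylhepta-1,5-diene, via alkenylborane 21 (not isolated)
Conditions: B-bromo-9-borabicyclo[3.3.1]nonane (1.1 equiv), CH2Cl2, 0 °C; then AcOH, 0 °C → rt; NaHCO3 aq
Reagents that add atoms: B-bromo-9-borabicyclo[3.3.1]nonane, BrB1C2CCCC1CCC2
Why: Syn bromoboration of the terminal alkyne (haloboration) delivers bromine to the internal carbon and boron to the terminal carbon, and protonolysis of the alkenyl–boron bond with acetic acid gives the 2-bromo-1-alkene while the trisubstituted olefin does not react.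

Step 12
Reactants: 17 tert-butyl{[(3R,6Z,10E)-13-chloro-6,10-dimethyl-3-(4,4,5,5-tetramethyl-1,3,2-dioxaborolan-2-yl)trideca-6,10-dien-1-yl]oxy}dimethylsilane; 22 2-bromo-6-methylhepta-1,5-diene
Product: 26 tert-butyl{[(3R,6Z,10E)-13-chloro-6,10-dimethyl-3-(6-methylhepta-1,5-dien-2-yl)trideca-6,10-dien-1-yl]oxy}dimethylsilane, via alkenyllithium 23 (not isolated), via alkenylboronate complex 24 (not isolated), via iodoboronate 25 (not isolated)
Conditions: 22 (1.6 equiv), tBuLi (3.2 equiv), THF, −78 °C; 17, −78 °C; I2 (2 equiv), THF/MeOH, −78 °C; NaOMe (4 equiv), MeOH, −78 °C → rt; Na2S2O3 aq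
Reagents that add atoms: none
Why: Bromine–lithium exchange on 22 gives alkenyllithium 23, which adds to the boron of 17 to form the tetracoordinate boronate complex 24; iodine then attacks the electron-rich alkene of 24 and the secondary alkyl group migrates from boron to the adjacent carbon as the iodonium opens, giving β-iodoboronic ester 25, from which methoxide triggers anti elimination of boron and iodide to reveal the methylidene group. The closest known reaction type is the Zweifel olefination of secondary pinacol boronic esters with 1-substituted vinyllithium reagents, a transition-metal-free stereospecific sp3–sp2 coupling. No ring is closed in this step; the 14-membered ring is formed only in step 16. No new stereocenter is created: the carbon–boron center set in step 9 migrates with retention of configuration, so (R)-17 is translated into the (R) configuration of ring C4, and the transient center at the former alkenyl carbon is erased in the elimination. The step needs chemoselective iodination of the boronate alkene in the presence of two trisubstituted olefins and the isopropylidene group, which is secured by the far higher nucleophilicity of the anionic alkenylboronate at −78 °C and by a limited amount of iodine, and it needs migration of carbon rather than oxygen, which the pinacol ligand ensures. The primary chloride and the silyl ether are inert to the organolithium at −78 °C, and the 1,1-disubstitution of the new alkene removes any question of E/Z geometry.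

Step 13
Reactants: 26 tert-butyl{[(3R,6Z,10E)-13-chloro-6,10-dimethyl-3-(6-methylhepta-1,5-dien-2-yl)trideca-6,10-dien-1-yl]oxy}dimethylsilane; 27 methyl 2-[bis(2,2,2-trifluoroethoxy)phosphoryl]acetate
Product: 29 methyl (5E,9Z,13R)-2-[bis(2,2,2-trifluoroethoxy)phosphoryl]-15-{[tert-butyl(dimethyl)silyl]oxy}-6,10-dimethyl-13-(6-methylhepta-1,5-dien-2-yl)pentadeca-5,9-dienoate (epimers at C2), via iodide 28 (not isolated)
Conditions: NaI (3 equiv), acetone, reflux; solvent exchange; 27 (2 equiv), NaH (1.9 equiv), DMF, 0 → 45 °C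
Reagents that add atoms: none
Why: Finkelstein exchange followed by SN2 C-alkylation of the soft sodium phosphonoacetate carbanion at the primary iodide (phosphonoacetate alkylation), with excess 27 to suppress dialkylation and a moderate temperature to limit elimination, gives the phosphonate whose phosphorus-bearing carbon is an epimeric mixture that is erased in step 16.

Step 14
Reactants: 29 methyl (5E,9Z,13R)-2-[bis(2,2,2-trifluoroethoxy)phosphoryl]-15-{[tert-butyl(dimethyl)silyl]oxy}-6,10-dimethyl-13-(6-methylhepta-1,5-dien-2-yl)pentadeca-5,9-dienoate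
Product: 30 methyl (5E,9Z,13R)-2-[bis(2,2,2-trifluoroethoxy)phosphoryl]-15-hydroxy-6,10-dimethyl-13-(6-methylhepta-1,5-dien-2-yl)pentadeca-5,9-dienoate
Conditions: HF·pyridine, pyridine, THF, 0 °C → rt
Reagents that add atoms: none
Why: Fluoride-mediated desilylation with pyridine-buffered HF·pyridine cleaves the primary silyl ether without deprotonating the phosphonoacetate or cleaving its trifluoroethyl esters.

Step 15
Reactants: 30 methyl (5E,9Z,13R)-2-[bis(2,2,2-trifluoroethoxy)phosphoryl]-15-hydroxy-6,10-dimethyl-13-(6-methylhepta-1,5-dien-2-yl)pentadeca-5,9-dienoate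
Product: 31 methyl (5E,9Z,13R)-2-[bis(2,2,2-trifluoroethoxy)phosphoryl]-6,10-dimethyl-13-(6-methylhepta-1,5-dien-2-yl)-15-oxopentadeca-5,9-dienoate
Conditions: Dess–Martin periodinane (1.3 equiv), NaHCO3, CH2Cl2, 0 °C → rt
Reagents that add atoms: none
Why: Dess–Martin oxidation of the primary alcohol under buffered, non-basic conditions gives the aldehyde without premature olefination and without risk to the stereocenter, which is β to the new carbonyl group.

Step 16
Reactants: 31 methyl (5E,9Z,13R)-2-[bis(2,2,2-trifluoroethoxy)phosphoryl]-6,10-dimethyl-13-(6-methylhepta-1,5-dien-2-yl)-15-oxopentadeca-5,9-dienoate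
Product: 32 methyl (1Z,4R,7Z,11E)-7,11-dimethyl-4-(6-methylhepta-1,5-dien-2-yl)cyclotetradeca-1,7,11-triene-1-carboxylate
Conditions: KN(SiMe3)2 (1.1 equiv), 18-crown-6 (5 equiv), THF (0.001 M), −78 → −20 °C
Reagents that add atoms: none
Why: Intramolecular Still–Gennari olefination (Z-selective Horner–Wadsworth–Emmons reaction): deprotonation at the phosphonate carbon and addition to the tethered aldehyde close the 14-membered carbocycle, the electron-poor bis(trifluoroethyl) phosphonate and the crown-complexed potassium ion make elimination from the first-formed adduct faster than its equilibration so that CO2Me ends cis to ring C3 (1Z), and 0.001 M dilution disfavours intermolecular olefination, while no stereocenter is formed or touched.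

Step 17
Reactants: 32 methyl (1Z,4R,7Z,11E)-7,11-dimethyl-4-(6-methylhepta-1,5-dien-2-yl)cyclotetradeca-1,7,11-triene-1-carboxylate
Product: 33 [(1Z,4R,7Z,11E)-7,11-dimethyl-4-(6-methylhepta-1,5-dien-2-yl)cyclotetradeca-1,7,11-trien-1-yl]methanol
Conditions: iBu2AlH (2.5 equiv), CH2Cl2, −78 °C; KNaC4H4O6 aq
Reagents that add atoms: none
Why: 1,2-Reduction of the conjugated ester with iBu2AlH at −78 °C (ester to allylic alcohol reduction) proceeds without conjugate reduction or olefin isomerisation and so delivers the hydroxymethyl group cis to ring C3 in the target.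

Compound list
1 | nerylacetone, (5Z)-6,10-dimethylundeca-5,9-dien-2-one | CC(=O)CC/C=C(/C)CCC=C(C)C | starting material
2 | diethyl (5Z)-6,10-dimethylundeca-1,5,9-trien-2-yl phosphate | C=C(OP(=O)(OCC)OCC)CC/C=C(/C)CCC=C(C)C | intermediate (not isolated)
3 | (5Z)-6,10-dimethylundeca-5,9-dien-1-yne | C#CCC/C=C(/C)CCC=C(C)C | intermediate
4 | dimethyl[(1E,5Z)-2,6,10-trimethylundeca-1,5,9-trien-1-yl]alane | C[Al](C)/C=C(\C)CC/C=C(/C)CCC=C(C)C | intermediate (not isolated)
5 | lithium butyl(dimethyl)[(1E,5Z)-2,6,10-trimethylundeca-1,5,9-trien-1-yl]aluminate | [Li+].CCCC[Al-](C)(C)/C=C(\C)CC/C=C(/C)CCC=C(C)C | intermediate (not isolated)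
6 | (3E,7Z)-4,8,12-trimethyltrideca-3,7,11-trien-1-ol | OCC/C=C(\C)CC/C=C(/C)CCC=C(C)C | intermediate
7 | (6Z,10E)-13-chloro-2,6,10-trimethyltrideca-2,6,10-triene | ClCC/C=C(\C)CC/C=C(/C)CCC=C(C)C | intermediate
8 | (6Z,10E)-3-bromo-13-chloro-2,6,10-trimethyltrideca-6,10-dien-2-ol (racemic) | ClCC/C=C(\C)CC/C=C(/C)CCC(Br)C(C)(C)O | intermediate (not isolated)
9 | 3-[(3Z,7E)-10-chloro-3,7-dimethyldeca-3,7-dien-1-yl]-2,2-dimethyloxirane (racemic) | ClCC/C=C(\C)CC/C=C(/C)CCC1OC1(C)C | intermediate
10 | (4Z,8E)-11-chloro-4,8-dimethylundeca-4,8-dienal | ClCC/C=C(\C)CC/C=C(/C)CCC=O | intermediate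
11 | (4Z,8E)-11-chloro-4,8-dimethylundeca-4,8-dien-1-ol | ClCC/C=C(\C)CC/C=C(/C)CCCO | intermediate
12 | (4Z,8E)-11-chloro-4,8-dimethylundeca-4,8-dien-1-yl 2,4,6-tri(propan-2-yl)benzoate | ClCC/C=C(\C)CC/C=C(/C)CCCOC(=O)c1c(C(C)C)cc(C(C)C)cc1C(C)C | intermediate
13 | (2-bromoethoxy)(tert-butyl)dimethylsilane | CC(C)(C)[Si](C)(C)OCCBr | starting material
14 | tert-butyldimethyl[2-(4,4,5,5-tetramethyl-1,3,2-dioxaborolan-2-yl)ethoxy]silane | CC(C)(C)[Si](C)(C)OCCB1OC(C)(C)C(C)(C)O1 | intermediate
15 | {(1S,4Z,8E)-11-chloro-4,8-dimethyl-1-[2,4,6-tri(propan-2-yl)benzoyloxy]undeca-4,8-dien-1-yl}lithium, as its (−)-sparteine complex | ClCC/C=C(\C)CC/C=C(/C)CC[C@H]([Li])OC(=O)c1c(C(C)C)cc(C(C)C)cc1C(C)C | intermediate (not isolated)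
16 | lithium {(1S,4Z,8E)-11-chloro-4,8-dimethyl-1-[2,4,6-tri(propan-2-yl)benzoyloxy]undeca-4,8-dien-1-yl}[2-(tert-butyldimethylsilyloxy)ethyl](pinacolato)borate | [Li+].ClCC/C=C(\C)CC/C=C(/C)CC[C@H]([B-]1(CCO[Si](C)(C)C(C)(C)C)OC(C)(C)C(C)(C)O1)OC(=O)c1c(C(C)C)cc(C(C)C)cc1C(C)C | intermediate (not isolated)
17 | tert-butyl{[(3R,6Z,10E)-13-chloro-6,10-dimethyl-3-(4,4,5,5-tetramethyl-1,3,2-dioxaborolan-2-yl)trideca-6,10-dien-1-yl]oxy}dimethylsilane | CC(C)(C)[Si](C)(C)OCC[C@H](B1OC(C)(C)C(C)(C)O1)CC/C(C)=C\CC/C(C)=C/CCCl | intermediate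
18 | sulcatone, 6-methylhept-5-en-2-one | CC(=O)CCC=C(C)C | starting material
19 | diethyl 6-methylhepta-1,5-dien-2-yl phosphate | C=C(OP(=O)(OCC)OCC)CCC=C(C)C | intermediate (not isolated)
20 | 6-methylhept-5-en-1-yne | C#CCCC=C(C)C | intermediate
21 | 9-[(1Z)-2-bromo-6-methylhepta-1,5-dien-1-yl]-9-borabicyclo[3.3.1]nonane | Br/C(CCC=C(C)C)=C\B1C2CCCC1CCC2 | intermediate (not isolated)
22 | 2-bromo-6-methylhepta-1,5-diene | C=C(Br)CCC=C(C)C | intermediate
23 | (6-methylhepta-1,5-dien-2-yl)lithium | [Li]C(=C)CCC=C(C)C | intermediate (not isolated)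
24 | lithium [(3R,6Z,10E)-1-(tert-butyldimethylsilyloxy)-13-chloro-6,10-dimethyltrideca-6,10-dien-3-yl](6-methylhepta-1,5-dien-2-yl)(pinacolato)borate | [Li+].CC(C)(C)[Si](C)(C)OCC[C@H]([B-]1(C(=C)CCC=C(C)C)OC(C)(C)C(C)(C)O1)CC/C(C)=C\CC/C(C)=C/CCCl | intermediate (not isolated)
25 | tert-butyl{[(3R,6Z,10E)-13-chloro-3-[1-iodo-6-methyl-2-(4,4,5,5-tetramethyl-1,3,2-dioxaborolan-2-yl)hept-5-en-2-yl]-6,10-dimethyltrideca-6,10-dien-1-yl]oxy}dimethylsilane (mixture at the boron-bearing carbon) | CC(C)(C)[Si](C)(C)OCC[C@H](C(CI)(CCC=C(C)C)B1OC(C)(C)C(C)(C)O1)CC/C(C)=C\CC/C(C)=C/CCCl | intermediate (not isolated)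
26 | tert-butyl{[(3R,6Z,10E)-13-chloro-6,10-dimethyl-3-(6-methylhepta-1,5-dien-2-yl)trideca-6,10-dien-1-yl]oxy}dimethylsilane | CC(C)(C)[Si](C)(C)OCC[C@H](C(=C)CCC=C(C)C)CC/C(C)=C\CC/C(C)=C/CCCl | intermediate
27 | methyl 2-[bis(2,2,2-trifluoroethoxy)phosphoryl]acetate | COC(=O)CP(=O)(OCC(F)(F)F)OCC(F)(F)F | starting material
28 | tert-butyl{[(3R,6Z,10E)-13-iodo-6,10-dimethyl-3-(6-methylhepta-1,5-dien-2-yl)trideca-6,10-dien-1-yl]oxy}dimethylsilane | CC(C)(C)[Si](C)(C)OCC[C@H](C(=C)CCC=C(C)C)CC/C(C)=C\CC/C(C)=C/CCI | intermediate (not isolated)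
29 | methyl (5E,9Z,13R)-2-[bis(2,2,2-trifluoroethoxy)phosphoryl]-15-{[tert-butyl(dimethyl)silyl]oxy}-6,10-dimethyl-13-(6-methylhepta-1,5-dien-2-yl)pentadeca-5,9-dienoate (epimers at C2) | CC(C)(C)[Si](C)(C)OCC[C@H](C(=C)CCC=C(C)C)CC/C(C)=C\CC/C(C)=C/CCC(C(=O)OC)P(=O)(OCC(F)(F)F)OCC(F)(F)F | intermediate
30 | methyl (5E,9Z,13R)-2-[bis(2,2,2-trifluoroethoxy)phosphoryl]-15-hydroxy-6,10-dimethyl-13-(6-methylhepta-1,5-dien-2-yl)pentadeca-5,9-dienoate (epimers at C2) | OCC[C@H](C(=C)CCC=C(C)C)CC/C(C)=C\CC/C(C)=C/CCC(C(=O)OC)P(=O)(OCC(F)(F)F)OCC(F)(F)F | intermediate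
31 | methyl (5E,9Z,13R)-2-[bis(2,2,2-trifluoroethoxy)phosphoryl]-6,10-dimethyl-13-(6-methylhepta-1,5-dien-2-yl)-15-oxopentadeca-5,9-dienoate (epimers at C2) | O=CC[C@H](C(=C)CCC=C(C)C)CC/C(C)=C\CC/C(C)=C/CCC(C(=O)OC)P(=O)(OCC(F)(F)F)OCC(F)(F)F | intermediate
32 | methyl (1Z,4R,7Z,11E)-7,11-dimethyl-4-(6-methylhepta-1,5-dien-2-yl)cyclotetradeca-1,7,11-triene-1-carboxylate | C=C(CCC=C(C)C)[C@H]1C/C=C(\C(=O)OC)CC/C=C(\C)CC/C=C(/C)CC1 | intermediate
33 | [(1Z,4R,7Z,11E)-7,11-dimethyl-4-(6-methylhepta-1,5-dien-2-yl)cyclotetradeca-1,7,11-trien-1-yl]methanol | C=C(CCC=C(C)C)[C@H]1C/C=C(\CO)CC/C=C(\C)CC/C=C(/C)CC1 | target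

Total step count: 17. Longest linear sequence: 14 steps (steps 1–7, 9, 12–17).

Steps most likely to fail

Step 16. Intermolecular olefination may outrun ring closure, and kinetic Z control may erode when the adduct forms inside a strained 14-membered transition state. The fallback fixes the enoate geometry before ring closure and closes the ring at C1–C14 by cross-coupling. It sets out from 26: Finkelstein exchange (NaI, acetone) gives iodide 28, isolated this time. HF·pyridine should give (3R,6Z,10E)-13-iodo-6,10-dimethyl-3-(6-methylhepta-1,5-dien-2-yl)trideca-6,10-dien-1-ol F1, and Dess–Martin oxidation the corresponding aldehyde (3R,6Z,10E)-13-iodo-6,10-dimethyl-3-(6-methylhepta-1,5-dien-2-yl)trideca-6,10-dienal F2. Intermolecular olefination with methyl 2-[bis(2,2,2-trifluoroethoxy)phosphoryl]-2-bromoacetate (KOtBu, 18-crown-6, THF, −78 °C) should give methyl (2E,5R,8Z,12E)-2-bromo-15-iodo-8,12-dimethyl-5-(6-methylhepta-1,5-dien-2-yl)pentadeca-2,8,12-trienoate F3, in which CO2Me is already cis to the chain. Zinc insertion into the primary carbon–iodine bond (Zn, LiCl, THF) should give the alkylzinc iodide [(3E,7Z,11R,13E)-14-bromo-15-methoxy-4,8-dimethyl-11-(6-methylhepta-1,5-dien-2-yl)-15-oxopentadeca-3,7,13-trien-1-yl](iodo)zinc F4. Slow addition of F4 to Pd(PPh3)4 in THF at 50 °C under high dilution should close the ring by intramolecular Negishi coupling with retention of the alkene geometry, and the route is rejoined at 32.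

Step 9. The boronate complex carries a silyloxy group β to boron and may lose it by elimination before the slow 1,2-shift of a primary alkyl group occurs; the lithiated benzoate may also partly racemise during the long lithiation. The fallback sets the carbon–boron center by catalysis instead. It sets out from aldehyde 10: Wittig reaction with ethyl (triphenylphosphoranylidene)acetate should give ethyl (2E,6Z,10E)-13-chloro-6,10-dimethyltrideca-2,6,10-trienoate F5. Copper-catalysed asymmetric conjugate borylation (CuCl, NaOtBu, B2pin2, MeOH, THF, with the ferrocenyl diphosphine 1-[2-(diphenylphosphino)ferrocenyl]ethyldicyclohexylphosphine in the enantiomer that delivers the 3R product) should give ethyl (3R,6Z,10E)-13-chloro-6,10-dimethyl-3-(4,4,5,5-tetramethyl-1,3,2-dioxaborolan-2-yl)trideca-6,10-dienoate F6. Reduction with iBu2AlH should give (3R,6Z,10E)-13-chloro-6,10-dimethyl-3-(4,4,5,5-tetramethyl-1,3,2-dioxaborolan-2-yl)trideca-6,10-dien-1-ol F7, and silylation (tert-butyldimethylsilyl chloride, imidazole) rejoins the route at 17.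

Step 12. Iodine may also attack the three electron-rich olefins of the chain, and complexation of the hindered secondary boronic ester by the 1-substituted alkenyllithium may be incomplete. The fallback forms the C4–C2' bond by auxiliary-controlled conjugate addition and needs no boron. It sets out from aldehyde 10: Horner–Wadsworth–Emmons reaction with diethyl {2-oxo-2-[(4S)-2-oxo-4-phenyl-1,3-oxazolidin-3-yl]ethyl}phosphonate (LiCl, iPr2NEt, MeCN) should give (4S)-3-[(2E,6Z,10E)-13-chloro-6,10-dimethyltrideca-2,6,10-trienoyl]-4-phenyl-1,3-oxazolidin-2-one F8. The alkenylcopper reagent made from the Grignard reagent of 22 and CuBr·SMe2 (THF/Me2S, −78 → −20 °C) should add to the magnesium-chelated s-cis imide on the face opposite the phenyl group and give (4S)-3-[(3R,6Z,10E)-13-chloro-6,10-dimethyl-3-(6-methylhepta-1,5-dien-2-yl)trideca-6,10-dienoyl]-4-phenyl-1,3-oxazolidin-2-one F9. Reductive removal of the auxiliary with LiBH4 (THF/MeOH) should give (3R,6Z,10E)-13-chloro-6,10-dimethyl-3-(6-methylhepta-1,5-dien-2-yl)trideca-6,10-dien-1-ol F10, and silylation (tert-butyldimethylsilyl chloride, imidazole) rejoins the route at 26.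

Further compounds
F1 | step 16 | (3R,6Z,10E)-13-iodo-6,10-dimethyl-3-(6-methylhepta-1,5-dien-2-yl)trideca-6,10-dien-1-ol | OCC[C@H](C(=C)CCC=C(C)C)CC/C(C)=C\CC/C(C)=C/CCI
F2 | step 16 | (3R,6Z,10E)-13-iodo-6,10-dimethyl-3-(6-methylhepta-1,5-dien-2-yl)trideca-6,10-dienal | O=CC[C@H](C(=C)CCC=C(C)C)CC/C(C)=C\CC/C(C)=C/CCI
F3 | step 16 | methyl (2E,5R,8Z,12E)-2-bromo-15-iodo-8,12-dimethyl-5-(6-methylhepta-1,5-dien-2-yl)pentadeca-2,8,12-trienoate | COC(=O)/C(Br)=C\C[C@H](C(=C)CCC=C(C)C)CC/C(C)=C\CC/C(C)=C/CCI
F4 | step 16 | [(3E,7Z,11R,13E)-14-bromo-15-methoxy-4,8-dimethyl-11-(6-methylhepta-1,5-dien-2-yl)-15-oxopentadeca-3,7,13-trien-1-yl](iodo)zinc | COC(=O)/C(Br)=C\C[C@H](C(=C)CCC=C(C)C)CC/C(C)=C\CC/C(C)=C/CC[Zn]I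
F5 | step 9 | ethyl (2E,6Z,10E)-13-chloro-6,10-dimethyltrideca-2,6,10-trienoate | CCOC(=O)/C=C/CC/C(C)=C\CC/C(C)=C/CCCl
F6 | step 9 | ethyl (3R,6Z,10E)-13-chloro-6,10-dimethyl-3-(4,4,5,5-tetramethyl-1,3,2-dioxaborolan-2-yl)trideca-6,10-dienoate | CCOC(=O)C[C@H](B1OC(C)(C)C(C)(C)O1)CC/C(C)=C\CC/C(C)=C/CCCl
F7 | step 9 | (3R,6Z,10E)-13-chloro-6,10-dimethyl-3-(4,4,5,5-tetramethyl-1,3,2-dioxaborolan-2-yl)trideca-6,10-dien-1-ol | OCC[C@H](B1OC(C)(C)C(C)(C)O1)CC/C(C)=C\CC/C(C)=C/CCCl
F8 | step 12 | (4S)-3-[(2E,6Z,10E)-13-chloro-6,10-dimethyltrideca-2,6,10-trienoyl]-4-phenyl-1,3-oxazolidin-2-one | O=C(/C=C/CC/C(C)=C\CC/C(C)=C/CCCl)N1[C@@H](c2ccccc2)COC1=O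
F9 | step 12 | (4S)-3-[(3R,6Z,10E)-13-chloro-6,10-dimethyl-3-(6-methylhepta-1,5-dien-2-yl)trideca-6,10-dienoyl]-4-phenyl-1,3-oxazolidin-2-one | O=C(C[C@H](C(=C)CCC=C(C)C)CC/C(C)=C\CC/C(C)=C/CCCl)N1[C@@H](c2ccccc2)COC1=O
F10 | step 12 | (3R,6Z,10E)-13-chloro-6,10-dimethyl-3-(6-methylhepta-1,5-dien-2-yl)trideca-6,10-dien-1-ol | OCC[C@H](C(=C)CCC=C(C)C)CC/C(C)=C\CC/C(C)=C/CCCl
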